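**Retrosynthetic overview**

1. Ring numbering used here: C1 (C=O), C2 (C–CH2OH), C3 (=CH), C4 (CHOH), C5 (quaternary C), C6 (CH–enol ester), C7 (C=CH–Ac). The enabling feature is that C3 and C7 are 1,5-related through C4–C5–C6, C3 is β and C7 is α to the C1 ketone, so an ether oxygen between C3 and C7 is a removable latent form; C3–C7 plus that oxygen is a 3-oxidopyrylium.
2. Key disconnection: bonds C2–C3 and C1–C7, both made in one intramolecular oxidopyrylium–alkyne (5+2) cycloaddition that dearomatises the heteroarene. The two-carbon partner is an alkynyl ether tethered to C7 through –O–CH(CH3)–CH2–, and these tether atoms later become the O=C(CH3)–CH= unit.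
3. The Z-enedione (C1=O, C7=CH, acetyl) is treated as a ring-opened 2-methylfuran: the tether oxolane is converted into that furan (SmI2 cut of the C7–O bridge bond, elimination at C3, Paal–Knorr) and the furan is opened by singlet oxygen in the last step.
4. Ring order: furan (bought) → pyranone (Achmatowicz) → in the key step the seven-membered carbocycle, its oxygen bridge and the fused oxolane → bridge opened → furan → furan opened.
5. Stereocontrol: the (R)-2-methyloxirane stereocentre in the tether sets the bridgeheads; these steer vinyl (C6), side chain (C5) and hydride (C4) and are then erased. The side-chain carbinol comes from a Corey–Bakshi–Shibata reduction, the E-enol ester from an E-alkenylboron.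

Key step: step 13

Assumption: stereocentres that are created only to be erased later (hemiketal carbon of 19 and 20, endoperoxide bridgeheads of 18 and 40, the ketone α-carbons of 28–32) form as mixtures and are left undefined in the SMILES.

**Route**

Step 1
Reactants: 1 3-chloropropanoyl chloride; 2 prop-1-en-2-ylmagnesium bromide
Product: 3 5-chloro-2-methylpent-1-en-3-one
Conditions: Fe(acac)3 (3 mol%), THF, −78 °C, slow addition of 2 (1.0 equiv)
Reagents that add atoms: none
Why: Iron-catalysed acylation of an alkenyl Grignard reagent by an acid chloride should stop at the ketone at −78 °C because the acid chloride is consumed faster than the product reacts.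

Step 2
Reactants: 3 5-chloro-2-methylpent-1-en-3-one
Product: 4 (R)-5-chloro-2-methylpent-1-en-3-ol
Conditions: (S)-2-methyl-CBS-oxazaborolidine (10 mol%), catecholborane, toluene, −78 °C
Reagents that add atoms: none
Why: In this Corey–Bakshi–Shibata reduction the oxazaborolidine should bind the carbonyl anti to the larger 2-propenyl group and deliver hydride to the face that gives the (R)-allylic alcohol, with 1,2-reduction outrunning hydroboration at low temperature.

Step 3
Reactants: 4 (R)-5-chloro-2-methylpent-1-en-3-ol
Product: 5 (R)-tert-butyl[(5-chloro-2-methylpent-1-en-3-yl)oxy]dimethylsilane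
Conditions: TBSCl, imidazole, DMF, 23 °C
Reagents that add atoms: tert-butyldimethylsilyl chloride, CC(C)(C)[Si](C)(C)Cl
Why: Standard silylation of a secondary allylic alcohol, which leaves the stereocentre untouched.

Step 4
Reactants: 5 (R)-tert-butyl[(5-chloro-2-methylpent-1-en-3-yl)oxy]dimethylsilane
Product: 6 (R)-tert-butyl[(5-iodo-2-methylpent-1-en-3-yl)oxy]dimethylsilane
Conditions: NaI, butan-2-one, 80 °C
Reagents that add atoms: sodium iodide, [Na+].[I-]
Why: Finkelstein exchange at the unhindered primary chloride, driven by precipitation of NaCl.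

Step 5
Reactants: 7 methyl 3-methylfuran-2-carboxylate
Product: 8 (3-methylfuran-2-yl)methanol
Conditions: LiAlH4, Et2O, 0 °C
Reagents that add atoms: none
Why: Hydride reduction of the ester to the furfuryl alcohol whose oxygen later becomes the ring oxygen of the pyrylium.

Step 6
Reactants: 8 (3-methylfuran-2-yl)methanol
Product: 9 tert-butyldimethyl[(3-methylfuran-2-yl)methoxy]silane
Conditions: TBSCl, imidazole, CH2Cl2, 23 °C
Reagents that add atoms: tert-butyldimethylsilyl chloride, CC(C)(C)[Si](C)(C)Cl
Why: Silylation masks the furfuryl alcohol for the organolithium steps and the TBS group can later be removed in the presence of a TIPS ether.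

Step 7
Reactants: 9 tert-butyldimethyl[(3-methylfuran-2-yl)methoxy]silane; 10 (R)-2-methyloxirane
Product: 12 (R)-1-[5-(tert-butyldimethylsilyloxymethyl)-4-methylfuran-2-yl]propan-2-ol, via 5-lithiofuran 11 (not isolated)
Conditions: n-BuLi, THF, 0 °C; then 10, BF3·OEt2, −78 °C
Reagents that add atoms: none
Why: α-Lithiation of the furan at its only free α-position and BF3-assisted opening of the epoxide at CH2 carry the oxirane stereocentre over unchanged.

Step 8
Reactants: 12 (R)-1-[5-(tert-butyldimethylsilyloxymethyl)-4-methylfuran-2-yl]propan-2-ol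
Product: 13 (E)-1,2-dichlorovinyl ether of 12
Conditions: KH (2.2 equiv), trichloroethene (1.1 equiv), THF, −40 → 23 °C
Reagents that add atoms: trichloroethene, ClC=C(Cl)Cl
Why: The potassium alkoxide should add anti to dichloroacetylene generated in situ from trichloroethene, the established entry to 1,2-dichlorovinyl ethers of secondary alcohols.

Step 9
Reactants: 13 (E)-1,2-dichlorovinyl ether of 12
Product: 16 3-(triisopropylsilyloxy)prop-1-ynyl ether of 12, via lithium alkoxyacetylide 14 (not isolated), via lithium propargylic alkoxide 15 (not isolated)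
Conditions: n-BuLi (2.5 equiv), THF, −78 → −40 °C; paraformaldehyde, −78 → 0 °C; TIPSOTf (1.0 equiv), −78 → 0 °C
Reagents that add atoms: formaldehyde (from paraformaldehyde), C=O; triisopropylsilyl trifluoromethanesulfonate, CC(C)[Si](C(C)C)(C(C)C)OS(=O)(=O)C(F)(F)F
Why: Dehydrochlorination and Cl–Li exchange give the lithium alkoxyacetylide, which is hydroxymethylated and silylated in the same flask so that the rearrangement-prone free 3-alkoxypropargyl alcohol is never isolated.

Step 10
Reactants: 16 3-(triisopropylsilyloxy)prop-1-ynyl ether of 12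
Product: 17 furfuryl alcohol (TBS removed)
Conditions: TBAF (1.05 equiv), THF, 0 °C
Reagents that add atoms: none
Why: Fluoride should cleave the primary TBS ether much faster than the primary TIPS ether, and the basic medium spares the acid-labile alkynyl ether.

Step 11
Reactants: 17 furfuryl alcohol
Product: 19 6-hydroxy-4-methyl-2H-pyran-3(6H)-one bearing the alkynyloxypropyl chain at C6, via furan endoperoxide 18 (not isolated)
Conditions: O2, visible light, tetraphenylporphyrin (cat.), CH2Cl2, −78 °C; then Me2S, −78 → 23 °C
Reagents that add atoms: dioxygen, O=O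
Why: Achmatowicz rearrangement in its photooxygenation form, in which singlet oxygen adds [4+2] to the electron-rich trialkylfuran, reduction gives the cis-enedione and the furfuryl hydroxyl closes the hemiketal under neutral conditions that the alkynyl ether tolerates.

Step 12
Reactants: 19 hydroxypyranone
Product: 20 6-acetoxypyranone
Conditions: Ac2O, DMAP (cat.), pyridine, CH2Cl2, 0 °C
Reagents that add atoms: acetic anhydride, CC(=O)OC(C)=O
Why: DMAP-catalysed acylation of the tertiary hemiketal hydroxyl installs the leaving group for ylide formation.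

Step 13
Reactants: 20 6-acetoxypyranone
Product: 22 tricyclic dienone cycloadduct, via 3-oxidopyrylium ylide 21 (not isolated)
Conditions: DBU (1.5 equiv), CH2Cl2 (0.01 M), 0 → 23 °C (kept below 40 °C)
Reagents that add atoms: none
Why: DBU removes the C2 proton and the tertiary acetate leaves to give the aromatic 3-oxidopyrylium ylide 21, whose C2 and C6 add suprafacially across the tethered alkynyl ether in a thermal (5+2) [π4s+π2s] cycloaddition, so the flat heteroarene is dearomatised into the seven-membered carbocycle while both new C–C bonds form in one operation; the closest known reaction type is the intramolecular oxidopyrylium–alkyne (5+2) cycloaddition of 6-substituted 6-acetoxypyranones. The seven-membered ring closes as the two-bond cycloaddition itself, the ylide oxygen remaining as the ether bridge of an 8-oxabicyclo[3.2.1]octadienone, and the oxolane closes in the fused mode because the three-atom CH2–CH(CH3)–O tether can only span C6 of the ylide and the oxygen-bearing alkyne carbon. The tether therefore fixes the regiochemistry (oxygenated alkyne carbon to C6, the CH2OTIPS-bearing carbon to C2) against the electronic preference of the alkynyl ether. The only new stereocentres are the two bridgeheads; they are set together by the face of the ylide that the alkyne takes, and this is controlled by the (R)-stereocentre of the tether, whose methyl group should lie pseudo-equatorial on the forming oxolane and on the side of the ring oxygen and not of C5–H. This control is remote and expected to be modest; the adduct of the other face is a diastereomer and would be removed here by chromatography, and dilution suppresses ylide dimerisation.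

Step 14
Reactants: 22 tricyclic dienone cycloadduct
Product: 23 trimethylsilyl enol ether of the vinyl adduct
Conditions: vinylmagnesium bromide, CuBr·SMe2 (20 mol%), TMSCl, THF, −78 °C; Et3N quench
Reagents that add atoms: vinylmagnesium bromide, C=C[Mg]Br; chlorotrimethylsilane, C[Si](C)(C)Cl
Why: In this copper-catalysed, TMSCl-accelerated conjugate addition the vinyl group should enter the enone on the exo face (the side of the oxygen bridge), which sets the CH(vinyl) centre, and the enolate is kept regiospecifically as its silyl enol ether.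

Step 15
Reactants: 23 trimethylsilyl enol ether; 6 (R)-tert-butyl[(5-iodo-2-methylpent-1-en-3-yl)oxy]dimethylsilane
Product: 25 α-alkylated bicyclic ketone with the new quaternary centre, via lithium enolate 24 (not isolated)
Conditions: MeLi, THF, 0 °C; then HMPA, 6 (2 equiv), −78 → 0 °C
Reagents that add atoms: none
Why: The lithium enolate released regiospecifically by MeLi should be alkylated by the primary iodide anti to the adjacent exo vinyl group, that is on the endo face over the sp2 two-carbon bridge that carries no endo substituent, which sets the quaternary centre with methyl cis and side chain trans to vinyl.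

Step 16
Reactants: 25 α-alkylated bicyclic ketone
Product: 26 endo secondary alcohol
Conditions: LiAlH4, THF, −78 → −20 °C
Reagents that add atoms: none
Why: Hydride should attack the only ketone from the exo face, because the endo face is closed by the new side chain and the two-carbon bridge, giving the carbinol with hydroxyl cis to the side chain.

Step 17
Reactants: 26 endo secondary alcohol
Product: 27 its tert-butyldimethylsilyl ether
Conditions: TBSOTf, 2,6-lutidine, CH2Cl2, −78 → 0 °C
Reagents that add atoms: tert-butyldimethylsilyl trifluoromethanesulfonate, CC(C)(C)[Si](C)(C)OS(=O)(=O)C(F)(F)F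
Why: The silyl triflate silylates the neopentylic alcohol under base-buffered conditions that the cyclic enol ether survives.

Step 18
Reactants: 27 silyl ether
Product: 28 oxygen-bridged keto alcohol
Conditions: PPTS (cat.), acetone/H2O, 23 °C
Reagents that add atoms: water, O
Why: Mild acid hydrolysis of the cyclic enol ether (C-protonation, oxocarbenium, water) reveals the ring ketone and frees the secondary alcohol, while the ether bridge should persist because its opening would be a retro-5-endo oxa-Michael process.

Step 19
Reactants: 28 oxygen-bridged keto alcohol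
Product: 29 oxygen-bridged diketone
Conditions: Dess–Martin periodinane, NaHCO3, CH2Cl2, 0 → 23 °C
Reagents that add atoms: none
Why: Buffered Dess–Martin oxidation of the only free alcohol gives the methyl ketone and erases the controlling stereocentre without base-induced β-elimination.

Step 20
Reactants: 29 oxygen-bridged diketone
Product: 30 monocyclic hydroxy diketone
Conditions: SmI2 (2.5 equiv), THF/MeOH, −78 °C
Reagents that add atoms: none
Why: SmI2 reduction of the α-alkoxy ketone (ketyl formation, then scission of the α C–O bond) should cut the bridge at the quaternary bridgehead, a known way to open oxa-bridged ketones, leaving the oxygen as a secondary hydroxyl on the other bridgehead and a 1,4-diketone.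

Step 21
Reactants: 30 monocyclic hydroxy diketone
Product: 32 cycloheptenone 1,4-diketone, via secondary mesylate 31 (not isolated)
Conditions: MsCl, Et3N, CH2Cl2, 0 °C; then DBU, 0 → 23 °C
Reagents that add atoms: none
Why: Mesylation and E1cB elimination through the enolate of the ring ketone should give the conjugated C=C, the mesylate being a far better leaving group than the β-silyloxy group.

Step 22
Reactants: 32 cycloheptenone 1,4-diketone
Product: 33 ring-fused 2-methylfuran
Conditions: PPTS (cat.), toluene, 4 Å MS, 70 °C
Reagents that add atoms: none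
Why: Paal–Knorr cyclodehydration of the 1,4-diketone gives the furan that masks the enedione and holds both future carbonyl carbons cis on the future exocyclic C=C.

Step 23
Reactants: 33 ring-fused 2-methylfuran; 34 4,4,5,5-tetramethyl-2-vinyl-1,3,2-dioxaborolane
Product: 35 (E)-alkenyl pinacol boronate
Conditions: second-generation Hoveyda–Grubbs catalyst (10 mol%), 34 (5 equiv), CH2Cl2, 40 °C
Reagents that add atoms: none
Why: Cross-metathesis with the vinylboronate should occur at the only monosubstituted alkene, the isopropenyl and trisubstituted alkenes being spectators, and give the E-alkenylboronate.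

Step 24
Reactants: 35 (E)-alkenyl pinacol boronate
Product: 36 potassium (E)-alkenyltrifluoroborate
Conditions: KHF2 (aq.), MeOH, 23 °C
Reagents that add atoms: potassium hydrogen difluoride, [K+].F[H-]F
Why: Standard conversion of a pinacol boronate into the trifluoroborate with retention of alkene geometry.

Step 25
Reactants: 36 potassium (E)-alkenyltrifluoroborate; 37 3-methylbut-2-enoic acid
Product: 38 (E)-enol ester
Conditions: Cu(OAc)2 (20 mol%), DMAP, 4 Å MS, O2 (1 atm), MeCN/CH2Cl2, 40 °C
Reagents that add atoms: none
Why: Copper-catalysed oxidative C–O coupling (Chan–Lam type) of an alkenyltrifluoroborate with a carboxylic acid is known to give enol esters with retention of the E geometry.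

Step 26
Reactants: 38 (E)-enol ester
Product: 39 furan triol
Conditions: HF·pyridine, pyridine, THF, 0 → 23 °C
Reagents that add atoms: none
Why: Buffered fluoride removes the two TBS ethers and the primary TIPS ether without touching the enol ester or the furan.

Step 27
Reactants: 39 furan triol
Product: 41 target compound (CNP0146349.1), via furan endoperoxide 40 (not isolated)
Conditions: O2, visible light, tetraphenylporphyrin (cat.), CH2Cl2, −78 °C; then Me2S, −78 → 0 °C
Reagents that add atoms: dioxygen, O=O
Why: [4+2] addition of singlet oxygen to the furan, which should react much faster than the isopropenyl, enol ester and senecioate alkenes, and reduction of the endoperoxide with Me2S should release the cis (Z) enedione under neutral, non-isomerising conditions.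

**Compound list**

1 | 3-chloropropanoyl chloride | ClCCC(Cl)=O | starting material
2 | prop-1-en-2-ylmagnesium bromide | CC(=C)[Mg]Br | starting material
3 | 5-chloro-2-methylpent-1-en-3-one | CC(=C)C(=O)CCCl | intermediate
4 | (R)-5-chloro-2-methylpent-1-en-3-ol | CC(=C)[C@H](O)CCCl | intermediate
5 | (R)-tert-butyl[(5-chloro-2-methylpent-1-en-3-yl)oxy]dimethylsilane | CC(=C)[C@H](O[Si](C)(C)C(C)(C)C)CCCl | intermediate
6 | (R)-tert-butyl[(5-iodo-2-methylpent-1-en-3-yl)oxy]dimethylsilane | CC(=C)[C@H](O[Si](C)(C)C(C)(C)C)CCI | intermediate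
7 | methyl 3-methylfuran-2-carboxylate | COC(=O)c1occc1C | starting material
8 | (3-methylfuran-2-yl)methanol | Cc1ccoc1CO | intermediate
9 | tert-butyldimethyl[(3-methylfuran-2-yl)methoxy]silane | Cc1ccoc1CO[Si](C)(C)C(C)(C)C | intermediate
10 | (R)-2-methyloxirane | C[C@@H]1CO1 | starting material
11 | 5-lithio derivative of 9 | Cc1cc([Li])oc1CO[Si](C)(C)C(C)(C)C | intermediate
12 | (R)-1-[5-(tert-butyldimethylsilyloxymethyl)-4-methylfuran-2-yl]propan-2-ol | C[C@@H](O)Cc1cc(C)c(CO[Si](C)(C)C(C)(C)C)o1 | intermediate
13 | (E)-1,2-dichlorovinyl ether of 12 | C[C@@H](O/C(Cl)=C\Cl)Cc1cc(C)c(CO[Si](C)(C)C(C)(C)C)o1 | intermediate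
14 | lithium alkoxyacetylide from 13 | C[C@@H](OC#C[Li])Cc1cc(C)c(CO[Si](C)(C)C(C)(C)C)o1 | intermediate
15 | lithium 3-alkoxyprop-2-yn-1-olate | C[C@@H](OC#CCO[Li])Cc1cc(C)c(CO[Si](C)(C)C(C)(C)C)o1 | intermediate
16 | 3-(triisopropylsilyloxy)prop-1-ynyl ether of 12 | C[C@@H](OC#CCO[Si](C(C)C)(C(C)C)C(C)C)Cc1cc(C)c(CO[Si](C)(C)C(C)(C)C)o1 | intermediate
17 | {3-methyl-5-[(R)-2-(3-triisopropylsilyloxyprop-1-ynyloxy)propyl]furan-2-yl}methanol | C[C@@H](OC#CCO[Si](C(C)C)(C(C)C)C(C)C)Cc1cc(C)c(CO)o1 | intermediate
18 | 2,5-endoperoxide of furan 17 (bridgeheads undefined) | C[C@@H](OC#CCO[Si](C(C)C)(C(C)C)C(C)C)CC12OOC(CO)(O1)C(C)=C2 | intermediate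
19 | 6-hydroxy-4-methyl-6-[(R)-2-(3-triisopropylsilyloxyprop-1-ynyloxy)propyl]-2H-pyran-3(6H)-one (both anomers) | C[C@@H](OC#CCO[Si](C(C)C)(C(C)C)C(C)C)CC1(O)OCC(=O)C(C)=C1 | intermediate
20 | 6-acetate of 19 | C[C@@H](OC#CCO[Si](C(C)C)(C(C)C)C(C)C)CC1(OC(C)=O)OCC(=O)C(C)=C1 | intermediate
21 | 4-methyl-6-substituted 3-oxidopyrylium ylide | C[C@@H](OC#CCO[Si](C(C)C)(C(C)C)C(C)C)Cc1cc(C)c([O-])c[o+]1 | intermediate
22 | cycloadduct: 3-methyl-7-(triisopropylsilyloxymethyl)-8-oxabicyclo[3.2.1]octa-3,6-dien-2-one whose C5 and C6 are joined by –CH2–CH(CH3)–O– (oxygen on C6; bridgeheads C1 R and C5 R; oxolane methyl carbon R, methyl on the side of the oxygen bridge) | O=C1C(C)=C[C@@]23C[C@@H](C)OC3=C(CO[Si](C(C)C)(C(C)C)C(C)C)[C@H]1O2 | intermediate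
23 | trimethylsilyl enol ether of 22 after conjugate addition (vinyl exo at C4) | C[Si](C)(C)OC1=C(C)[C@@H](C=C)[C@@]23C[C@@H](C)OC3=C(CO[Si](C(C)C)(C(C)C)C(C)C)[C@H]1O2 | intermediate
24 | lithium enolate from 23 | [Li]OC1=C(C)[C@@H](C=C)[C@@]23C[C@@H](C)OC3=C(CO[Si](C(C)C)(C(C)C)C(C)C)[C@H]1O2 | intermediate
25 | bicyclic ketone with quaternary C3 (methyl exo, silyloxy-isopropenyl-propyl chain endo, vinyl exo at C4) | O=C1[C@](C)(CC[C@@H](O[Si](C)(C)C(C)(C)C)C(C)=C)[C@@H](C=C)[C@@]23C[C@@H](C)OC3=C(CO[Si](C(C)C)(C(C)C)C(C)C)[C@H]1O2 | intermediate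
26 | endo C2 alcohol of 25 | O[C@@H]1[C@](C)(CC[C@@H](O[Si](C)(C)C(C)(C)C)C(C)=C)[C@@H](C=C)[C@@]23C[C@@H](C)OC3=C(CO[Si](C(C)C)(C(C)C)C(C)C)[C@H]1O2 | intermediate
27 | tert-butyldimethylsilyl ether of 26 | CC(C)(C)[Si](C)(C)O[C@@H]1[C@](C)(CC[C@@H](O[Si](C)(C)C(C)(C)C)C(C)=C)[C@@H](C=C)[C@@]23C[C@@H](C)OC3=C(CO[Si](C(C)C)(C(C)C)C(C)C)[C@H]1O2 | intermediate
28 | 8-oxabicyclo[3.2.1]octan-6-one with (R)-2-hydroxypropyl on bridgehead C5 and CH(CH2OTIPS) at C7 (C7 epimers; in equilibrium with its cyclic hemiketal) | CC(C)(C)[Si](C)(C)O[C@@H]1[C@](C)(CC[C@@H](O[Si](C)(C)C(C)(C)C)C(C)=C)[C@@H](C=C)[C@@]2(C[C@@H](C)O)O[C@@H]1C(CO[Si](C(C)C)(C(C)C)C(C)C)C2=O | intermediate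
29 | bridged diketone (2-oxopropyl on bridgehead C5) | CC(C)(C)[Si](C)(C)O[C@@H]1[C@](C)(CC[C@@H](O[Si](C)(C)C(C)(C)C)C(C)=C)[C@@H](C=C)[C@@]2(CC(C)=O)O[C@@H]1C(CO[Si](C(C)C)(C(C)C)C(C)C)C2=O | intermediate
30 | 3-hydroxy-7-(2-oxopropyl)cycloheptanone (epimers at the two ketone α-carbons) | CC(C)(C)[Si](C)(C)O[C@@H]1[C@](C)(CC[C@@H](O[Si](C)(C)C(C)(C)C)C(C)=C)[C@@H](C=C)C(CC(C)=O)C(=O)C(CO[Si](C(C)C)(C(C)C)C(C)C)[C@H]1O | intermediate
31 | methanesulfonate of 30 | CC(C)(C)[Si](C)(C)O[C@@H]1[C@](C)(CC[C@@H](O[Si](C)(C)C(C)(C)C)C(C)=C)[C@@H](C=C)C(CC(C)=O)C(=O)C(CO[Si](C(C)C)(C(C)C)C(C)C)[C@H]1OS(C)(=O)=O | intermediate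
32 | 7-(2-oxopropyl)cyclohept-2-en-1-one (C7 epimers) | CC(C)(C)[Si](C)(C)O[C@H]1C=C(CO[Si](C(C)C)(C(C)C)C(C)C)C(=O)C(CC(C)=O)[C@H](C=C)[C@@]1(C)CC[C@@H](O[Si](C)(C)C(C)(C)C)C(C)=C | intermediate
33 | 2-methyl-4H-cyclohepta[b]furan (vinyl at C4, quaternary C5, OTBS at C6, C7=C8 with CH2OTIPS on C8) | CC(C)(C)[Si](C)(C)O[C@H]1C=C(CO[Si](C(C)C)(C(C)C)C(C)C)c2oc(C)cc2[C@H](C=C)[C@@]1(C)CC[C@@H](O[Si](C)(C)C(C)(C)C)C(C)=C | intermediate
34 | 4,4,5,5-tetramethyl-2-vinyl-1,3,2-dioxaborolane | C=CB1OC(C)(C)C(C)(C)O1 | starting material
35 | (E)-alkenyl pinacol boronate of 33 | CC(C)(C)[Si](C)(C)O[C@H]1C=C(CO[Si](C(C)C)(C(C)C)C(C)C)c2oc(C)cc2[C@H](/C=C/B2OC(C)(C)C(C)(C)O2)[C@@]1(C)CC[C@@H](O[Si](C)(C)C(C)(C)C)C(C)=C | intermediate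
36 | potassium (E)-alkenyltrifluoroborate | CC(C)(C)[Si](C)(C)O[C@H]1C=C(CO[Si](C(C)C)(C(C)C)C(C)C)c2oc(C)cc2[C@H](/C=C/[B-](F)(F)F)[C@@]1(C)CC[C@@H](O[Si](C)(C)C(C)(C)C)C(C)=C.[K+] | intermediate
37 | 3-methylbut-2-enoic acid | CC(C)=CC(O)=O | starting material
38 | (E)-enol 3-methylbut-2-enoate, fully silylated furan | CC(C)(C)[Si](C)(C)O[C@H]1C=C(CO[Si](C(C)C)(C(C)C)C(C)C)c2oc(C)cc2[C@H](/C=C/OC(=O)C=C(C)C)[C@@]1(C)CC[C@@H](O[Si](C)(C)C(C)(C)C)C(C)=C | intermediate
39 | furan triol | O[C@H]1C=C(CO)c2oc(C)cc2[C@H](/C=C/OC(=O)C=C(C)C)[C@@]1(C)CC[C@@H](O)C(C)=C | intermediate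
40 | 2,5-endoperoxide of furan 39 (bridgeheads undefined) | O[C@H]1C=C(CO)C23OOC(C)(O2)C=C3[C@H](/C=C/OC(=O)C=C(C)C)[C@@]1(C)CC[C@@H](O)C(C)=C | intermediate
41 | CNP0146349.1 | C=C(C)[C@H](O)CC[C@@]1(C)[C@@H](O)C=C(CO)C(=O)/C(=C\C(C)=O)[C@@H]1/C=C/OC(=O)C=C(C)C | target

**Step count and risks**

Total step count: 27. Longest linear sequence: 23 steps (steps 5–27, from 7); the side-chain iodide 6 is made in a four-step branch (steps 1–4).

Steps most likely to fail:

1. Step 13. The remote tether stereocentre may discriminate the two faces of the ylide only weakly, lowering the amount of the needed diastereomer, and the alkynyl ether may undergo retro-ene loss or ylide dimerisation may compete if the cycloaddition is slow. The sense of substrate control could also be reversed simply by starting from (S)-2-methyloxirane. The fallback moves facial control from the substrate to a catalyst. It sets out from 19, which is acylated with 4-(methylsulfanyl)benzoyl chloride to the hemiketal 4-(methylsulfanyl)benzoate F1. F1 is then cyclised under dual catalysis by a chiral primary-amine thiourea and an achiral diaryl thiourea with AcOH in toluene at 23–40 °C, through an aminopyrylium, with the catalyst antipode chosen to reinforce the tether. The fallback returns to the route at 22.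

2. Step 15. SN2 attack of a tetrasubstituted enolate on an unactivated primary iodide on the concave face may be slow, and O-alkylation, elimination of HI from 6 or attack syn to the vinyl group may take over. The fallback replaces the substitution by a conjugate addition and sets out from 23 and 3. Compound 3 is dehydrochlorinated with Et3N to 2-methylpenta-1,4-dien-3-one F2. The lithium enolate 24, made from 23 with MeLi, adds at −78 °C to the unsubstituted vinyl terminus of F2 to give the Michael adduct diketone F3. Corey–Bakshi–Shibata reduction ((S)-2-methyl-CBS-oxazaborolidine, catecholborane) of the unhindered cross-conjugated ketone, the ring ketone being neopentylic on both sides, gives the (R)-allylic alcohol F4. Silylation with TBSCl and imidazole returns to the route at 25.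

3. Step 23. Metathesis at the α-branched, hindered vinyl group may stall, the catalyst may be tied up by the furan, or the isopropenyl group may take part. The fallback is a Heck-type C–H borylation that sets out from 33. A palladium-catalysed boryl-Heck reaction with B-chlorocatecholborane (Pd2(dba)3, bulky phosphine, LiOTf, Cy2NMe, PhCF3, 70 °C) gives the (E)-alkenyl catechol boronate F5. Exchange with pinacol and Et3N returns to the route at 35.

Further compounds
F1 | step 13 | hemiketal 4-(methylsulfanyl)benzoate of 19 | C[C@@H](OC#CCO[Si](C(C)C)(C(C)C)C(C)C)CC1(OC(=O)c2ccc(SC)cc2)OCC(=O)C(C)=C1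
F2 | step 15 | 2-methylpenta-1,4-dien-3-one | C=CC(=O)C(C)=C
F3 | step 15 | Michael adduct diketone (4-methyl-3-oxopent-4-enyl chain on the quaternary carbon) | O=C1[C@](C)(CCC(=O)C(C)=C)[C@@H](C=C)[C@@]23C[C@@H](C)OC3=C(CO[Si](C(C)C)(C(C)C)C(C)C)[C@H]1O2
F4 | step 15 | (R)-allylic alcohol, desilyl analogue of 25 | O=C1[C@](C)(CC[C@@H](O)C(C)=C)[C@@H](C=C)[C@@]23C[C@@H](C)OC3=C(CO[Si](C(C)C)(C(C)C)C(C)C)[C@H]1O2
F5 | step 23 | (E)-alkenyl catechol boronate of 33 | CC(C)(C)[Si](C)(C)O[C@H]1C=C(CO[Si](C(C)C)(C(C)C)C(C)C)c2oc(C)cc2[C@H](/C=C/B2Oc3ccccc3O2)[C@@]1(C)CC[C@@H](O[Si](C)(C)C(C)(C)C)C(C)=C
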